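**Retrosynthetic overview**

1. Key disconnection C14'–C15' (carotenoid locants): the C30 chain is completed in one flask from the C20 furanoid aldehyde (C15 = CHO), the one-carbon linchpin CH2(Bpin)2 (becomes C15') and the C9 iodotrienal (C14'–I), by boron-Wittig olefination followed by Suzuki–Miyaura coupling.
2. Enabling feature: C15' is an unbranched sp2 CH between the E-disubstituted double bond C15=C15' and the sp2–sp2 single bond to C14'H=C13'(CH3). One carbon carrying two borons can therefore spend one boron on the double bond and the other on the single bond, under base-only conditions that the acid-labile bis-allylic O–C8 bond of the dihydrofuran ring tolerates.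
3. C20 aldehyde: dihydrofuran (O–C8) from Ag(I) 5-endo closure of an α-hydroxyallene (axis to C8); allene from anti-SN2' CuH reduction of a 5,6-epoxy-7-yne; epoxide from OH-directed epoxidation (C5); C6–C7 from Sonogashira coupling of an enol triflate with a C10 enyne (HWE); C3 from asymmetric transfer hydrogenation of ketoisophorone.
4. Ring order: cyclohexene ring (bought) → oxirane (temporary) → 2,5-dihydrofuran (last ring, closed before the chain is completed).
5. C9 iodotrienal: Negishi methylalumination/iodination of propargyl alcohol, then two Wittig homologations.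

Key step: step 19

Remark: carotenoid locants are used (ring C1–C6, ring oxygen between C5 and C8, chain C7–C15 then C15'–C8'); the target is read as the all-E (3R,5R,8R) isomer, i.e. O3 and the ring oxygen cis on the six-membered ring and C9 cis to C4 on the dihydrofuran.

Remark: the route rests on two stereochemical assignments taken from mechanism and not checked against data: CuH opens the propargylic oxirane anti (step 10), and the (R,R)-Ru catalyst gives the (4R)-alcohol (step 1).

Remark: from step 11 on, all operations are kept acid-free (Et3N-deactivated silica) and in dim light.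

**Route**

Step 1
Reactants: 1 ketoisophorone (2,6,6-trimethylcyclohex-2-ene-1,4-dione)
Product: 2 (4R)-4-hydroxy-2,6,6-trimethylcyclohex-2-en-1-one
Conditions: RuCl(p-cymene)[(R,R)-TsDPEN] (1 mol%), i-PrOH, rt
Reagents that add atoms: none
Why: Noyori–Ikariya asymmetric transfer hydrogenation should reduce the less hindered, CH=/CH2-flanked C4 carbonyl and leave the carbonyl between C(CH3)= and C(CH3)2 untouched, and the (R,R)-ligand, with the alkenyl arm in the position an aryl group takes in the CH/π transition state, should set the (4R) carbinol that becomes C3 of the target.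

Step 2
Reactants: 2 (4R)-4-hydroxy-2,6,6-trimethylcyclohex-2-en-1-one
Product: 3 (4R)-2,6,6-trimethyl-4-(triethylsilyloxy)cyclohex-2-en-1-one
Conditions: TESCl, imidazole, CH2Cl2, 0 °C
Reagents that add atoms: chlorotriethylsilane, CC[Si](Cl)(CC)CC
Why: Standard silylation of the secondary alcohol protects it against the hydride and triflating reagents of step 3 with a group that can later be removed beside a TBDPS ether.

Step 3
Reactants: 3 (4R)-2,6,6-trimethyl-4-(triethylsilyloxy)cyclohex-2-en-1-one
Product: 5 (4S)-2,6,6-trimethyl-4-(triethylsilyloxy)cyclohex-1-en-1-yl trifluoromethanesulfonate, via lithium enolate 4 (not isolated)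
Conditions: L-Selectride, THF, −78 °C; then PhNTf2, −78 °C → rt
Reagents that add atoms: N-phenylbis(trifluoromethanesulfonimide), O=S(=O)(N(c1ccccc1)S(=O)(=O)C(F)(F)F)C(F)(F)F
Why: Conjugate hydride addition of the bulky borohydride to the hindered enone gives the tetrasubstituted enolate regiospecifically (the other α-carbon is quaternary) and O-triflation traps it (reductive triflation), with the silyloxy stereocentre untouched (its descriptor changes to S only by CIP priority).

Step 4
Reactants: 6 (2E)-3-methylpent-2-en-4-yn-1-ol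
Product: 8 ethyl (2E,4E,6E)-3,7-dimethylnona-2,4,6-trien-8-ynoate, via enynal 7 (not isolated)
Conditions: MnO2, CH2Cl2, rt, filter; then triethyl 3-methyl-4-phosphonocrotonate, LiHMDS, THF, −78 → 0 °C
Reagents that add atoms: triethyl 3-methyl-4-phosphonocrotonate, CCOC(=O)C=C(C)CP(=O)(OCC)OCC
Why: MnO2 oxidation of the allylic alcohol followed by Horner–Wadsworth–Emmons olefination with the stabilised C5 phosphonate anion should give the new disubstituted double bond E, and the minor 2Z isomer that stems from the reagent is removed by chromatography at this stage.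

Step 5
Reactants: 8 ethyl (2E,4E,6E)-3,7-dimethylnona-2,4,6-trien-8-ynoate
Product: 9 (2E,4E,6E)-3,7-dimethylnona-2,4,6-trien-8-yn-1-ol
Conditions: DIBAL-H (2.2 equiv), CH2Cl2, −78 °C; Rochelle salt
Reagents that add atoms: none
Why: DIBAL-H 1,2-reduction of the conjugated ester gives the allylic alcohol without touching the terminal alkyne at low temperature, so that no enoate is present in the later CuH step.

Step 6
Reactants: 9 (2E,4E,6E)-3,7-dimethylnona-2,4,6-trien-8-yn-1-ol
Product: 10 tert-butyl{[(2E,4E,6E)-3,7-dimethylnona-2,4,6-trien-8-yn-1-yl]oxy}diphenylsilane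
Conditions: TBDPSCl, imidazole, DMF, rt
Reagents that add atoms: tert-butylchlorodiphenylsilane, CC(C)(C)[Si](Cl)(c1ccccc1)c1ccccc1
Why: Silylation masks the primary allylic hydroxyl, which would otherwise direct the vanadium epoxidation of step 9 to the wrong double bond.

Step 7
Reactants: 5 (4S)-2,6,6-trimethyl-4-(triethylsilyloxy)cyclohex-1-en-1-yl trifluoromethanesulfonate; 10 tert-butyl{[(2E,4E,6E)-3,7-dimethylnona-2,4,6-trien-8-yn-1-yl]oxy}diphenylsilane
Product: 11 tert-butyl({(2E,4E,6E)-3,7-dimethyl-9-[(4S)-2,6,6-trimethyl-4-(triethylsilyloxy)cyclohex-1-en-1-yl]nona-2,4,6-trien-8-yn-1-yl}oxy)diphenylsilane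
Conditions: Pd(PPh3)4 (5 mol%), CuI (10 mol%), Et3N, DMF, rt
Reagents that add atoms: none
Why: Sonogashira coupling of the enol triflate with the terminal enyne forms C6–C7 and delivers the whole C20 skeleton with all chain double bonds already E.

Step 8
Reactants: 11 bis-silyl ether from step 7
Product: 12 (1S)-4-[(3E,5E,7E)-9-(tert-butyldiphenylsilyloxy)-3,7-dimethylnona-3,5,7-trien-1-yn-1-yl]-3,5,5-trimethylcyclohex-3-en-1-ol
Conditions: PPTS (cat.), MeOH–CH2Cl2, 0 °C
Reagents that add atoms: none
Why: Mild acid-catalysed methanolysis cleaves the secondary triethylsilyl ether far faster than the primary TBDPS ether and frees the homoallylic C3–OH needed as directing group.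

Step 9
Reactants: 12 homoallylic alcohol from step 8
Product: 13 (1R,3R,6R)-6-[(3E,5E,7E)-9-(tert-butyldiphenylsilyloxy)-3,7-dimethylnona-3,5,7-trien-1-yn-1-yl]-1,5,5-trimethyl-7-oxabicyclo[4.1.0]heptan-3-ol (epoxide cis to OH)
Conditions: VO(acac)2 (5 mol%), t-BuOOH, toluene, 0 °C → rt
Reagents that add atoms: tert-butyl hydroperoxide, CC(C)(C)OO
Why: In this hydroxyl-directed vanadium-catalysed epoxidation the V(V) alkoxide of the homoallylic C3–OH should deliver the peroxide oxygen to the same face of C5=C6, which sets C5 (R) and C6 (R) cis to the hydroxyl, while the undirected triene is left alone.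

Step 10
Reactants: 13 syn-epoxy alcohol from step 9
Product: 14 (1R,3R)-4-[(3E,5E,7E)-9-(tert-butyldiphenylsilyloxy)-3,7-dimethylnona-1,3,5,7-tetraen-1-ylidene]-3,5,5-trimethylcyclohexane-1,3-diol with (S)-allene axis (H-8 anti and C-9 syn to the C5–OH)
Conditions: CuCl (5 mol%), IPr·HCl (5 mol%), NaOt-Bu (15 mol%), (EtO)2MeSiH, toluene, 0 °C → rt; aq. NaOH work-up
Reagents that add atoms: none
Why: In this copper hydride-catalysed SN2' reduction of a propargylic oxirane, syn-hydrocupration of C7≡C8 and anti β-alkoxide elimination should put hydride on C8 opposite to the breaking C6–O bond (net anti), so the C6 centre is translated into the (S) axis with C9 on the side of the new C5–OH, whereas an oxygen-bound aluminium hydride would deliver syn and give the other axis.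

Step 11
Reactants: 14 α-hydroxyallene from step 10
Product: 15 (2R,6R,7aR)-2-[(2E,4E,6E)-8-(tert-butyldiphenylsilyloxy)-6-methylocta-2,4,6-trien-2-yl]-4,4,7a-trimethyl-2,4,5,6,7,7a-hexahydro-1-benzofuran-6-ol
Conditions: AgNO3 (20 mol%), CaCO3, acetone–H2O, rt, dark
Reagents that add atoms: none
Why: Silver(I)-catalysed 5-endo cycloisomerisation of the α-hydroxyallene (O5 adds to C8, then protodemetalation at C7) closes the 2,5-dihydrofuran, and because O5 attacks in the C5–C6–C7 plane while H8 and C9 keep their sides the (S) axis becomes (8R) with C9 cis to C4 (axis-to-centre chirality transfer), the CaCO3 buffer guarding the acid-labile C8–O bond.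

Step 12
Reactants: 15 furanoid silyl ether from step 11
Product: 16 (2R,6R,7aR)-2-[(2E,4E,6E)-8-hydroxy-6-methylocta-2,4,6-trien-2-yl]-4,4,7a-trimethyl-2,4,5,6,7,7a-hexahydro-1-benzofuran-6-ol
Conditions: TBAF, THF, 0 °C → rt
Reagents that add atoms: none
Why: Fluoride desilylation is basic and therefore leaves the acid-sensitive C8 stereocentre untouched.

Step 13
Reactants: 16 furanoid diol from step 12
Product: 17 (2E,4E,6E)-7-[(2R,6R,7aR)-6-hydroxy-4,4,7a-trimethyl-2,4,5,6,7,7a-hexahydro-1-benzofuran-2-yl]-3-methylocta-2,4,6-trienal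
Conditions: MnO2, CH2Cl2, rt, dark
Reagents that add atoms: none
Why: MnO2 oxidises only the allylic (trienylic) primary alcohol and leaves the saturated secondary C3–OH, giving the C20 hydroxy aldehyde without protecting groups.

Step 14
Reactants: 18 prop-2-yn-1-ol
Product: 20 (2E)-3-iodo-2-methylprop-2-en-1-ol, via alkenylalane 19 (not isolated)
Conditions: Me3Al (3 equiv), Cp2ZrCl2 (0.25 equiv), CH2Cl2, 0 °C → rt; then I2, THF, −30 → 0 °C
Reagents that add atoms: trimethylaluminium, C[Al](C)C; iodine, II
Why: Zirconium-catalysed methylalumination (Negishi carboalumination) adds CH3 and Al syn across the alkyne with Al on the terminal carbon, and iodinolysis with retention gives the (E)-iodoalkene that becomes C14'(I)=C13'(CH3).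

Step 15
Reactants: 20 (2E)-3-iodo-2-methylprop-2-en-1-ol
Product: 22 ethyl (2E,4E)-5-iodo-4-methylpenta-2,4-dienoate, via iodoenal 21 (not isolated)
Conditions: MnO2, CH2Cl2, rt; then Ph3P=CHCO2Et, rt
Reagents that add atoms: ethyl (triphenylphosphoranylidene)acetate, CCOC(=O)C=P(c1ccccc1)(c1ccccc1)c1ccccc1
Why: Tandem allylic oxidation–Wittig olefination traps the volatile iodoenal as it forms, and the stabilised ylide gives the E double bond.

Step 16
Reactants: 22 ethyl (2E,4E)-5-iodo-4-methylpenta-2,4-dienoate
Product: 23 (2E,4E)-5-iodo-4-methylpenta-2,4-dien-1-ol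
Conditions: DIBAL-H (2.2 equiv), CH2Cl2, −78 °C; Rochelle salt
Reagents that add atoms: none
Why: DIBAL-H 1,2-reduction of the dienoate gives the dienol, and the vinyl iodide is inert to the hydride at −78 °C.

Step 17
Reactants: 23 (2E,4E)-5-iodo-4-methylpenta-2,4-dien-1-ol
Product: 24 (2E,4E)-5-iodo-4-methylpenta-2,4-dienal
Conditions: MnO2, CH2Cl2, rt
Reagents that add atoms: none
Why: MnO2 oxidation of the dienylic alcohol gives the dienal without E/Z scrambling.

Step 18
Reactants: 24 (2E,4E)-5-iodo-4-methylpenta-2,4-dienal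
Product: 25 (2E,4E,6E)-7-iodo-2,6-dimethylhepta-2,4,6-trienal
Conditions: Ph3P=C(CH3)CHO, toluene, 80 °C
Reagents that add atoms: 2-(triphenylphosphoranylidene)propanal, CC(C=O)=P(c1ccccc1)(c1ccccc1)c1ccccc1
Why: Wittig olefination with the stabilised formyl ylide gives the (E)-2-methyl enal directly, and the α-branched product is too unreactive toward the ylide to be homologated a second time.

Step 19
Reactants: 17 C20 furanoid hydroxy aldehyde from step 13; 25 (2E,4E,6E)-7-iodo-2,6-dimethylhepta-2,4,6-trienal
Product: 27 (3R,5R,8R)-3-hydroxy-5,8-epoxy-5,8-dihydro-8'-apo-β-caroten-8'-al (the target), via alkenyl boronate 26 (not isolated)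
Conditions: CH2(Bpin)2 (2.3 equiv), LiTMP (2.2 equiv), THF, 0 °C; add 17, −78 °C → rt; then 25, Pd(PPh3)4 (5 mol%), TlOEt, THF–H2O, rt, dark
Reagents that add atoms: bis(pinacolato)borylmethane, CC1(C)OB(CB2OC(C)(C)C(C)(C)O2)OC1(C)C
Why: The α-lithio gem-diboronate adds 1,2 to the C15 aldehyde and the β-alkoxy gem-diboronate loses lithium pinacolborate by syn B–O elimination to give the (E)-C15=C15' alkenyl boronate 26, which without isolation transmetallates (ethoxide ate complex) to the alkenylpalladium(II) iodide from oxidative addition of 25 and reductively eliminates to form C14'–C15' with retention of both alkene geometries. The closest known reaction types are the boron-Wittig olefination of aldehydes with geminal bis(boronates) and the Suzuki–Miyaura alkenyl–alkenyl coupling used for polyenes. No ring is closed and no stereocentre is created; the only new stereo element, the C15=C15' geometry, is controlled by the syn-elimination course of the boron-Wittig step. The step needs 1,2-addition instead of γ-deprotonation or conjugate addition to the trienal, which the boron-stabilised carbanion at −78 °C secures (one extra equivalent is consumed by the C3–OH), and it needs transmetallation of the sp2 C–B bond only, which is much faster than that of the sp3 C–B bonds of leftover CH2(Bpin)2. The dihydrofuran and C8 survive because the whole operation is basic and free of Lewis acids. C15' thus enters as a CH with two borons, one spent on the double bond and one on the single bond, so that two unprotected fragments give the complete C30 nonaene chromophore in one flask.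

**Compound list**

1 | ketoisophorone (2,6,6-trimethylcyclohex-2-ene-1,4-dione) | O=C1C=C(C)C(=O)C(C)(C)C1 | starting material
2 | (4R)-4-hydroxy-2,6,6-trimethylcyclohex-2-en-1-one | O=C1C(C)=C[C@H](O)CC1(C)C | intermediate
3 | (4R)-2,6,6-trimethyl-4-(triethylsilyloxy)cyclohex-2-en-1-one | O=C1C(C)=C[C@H](O[Si](CC)(CC)CC)CC1(C)C | intermediate
4 | lithium (4S)-2,6,6-trimethyl-4-(triethylsilyloxy)cyclohex-1-en-1-olate | [Li]OC1=C(C)C[C@H](O[Si](CC)(CC)CC)CC1(C)C | intermediate
5 | (4S)-2,6,6-trimethyl-4-(triethylsilyloxy)cyclohex-1-en-1-yl trifluoromethanesulfonate | O=S(=O)(OC1=C(C)C[C@H](O[Si](CC)(CC)CC)CC1(C)C)C(F)(F)F | intermediate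
6 | (2E)-3-methylpent-2-en-4-yn-1-ol | C#C/C(C)=C/CO | starting material
7 | (2E)-3-methylpent-2-en-4-ynal | C#C/C(C)=C/C=O | intermediate
8 | ethyl (2E,4E,6E)-3,7-dimethylnona-2,4,6-trien-8-ynoate | C#C/C(C)=C/C=C/C(C)=C/C(=O)OCC | intermediate
9 | (2E,4E,6E)-3,7-dimethylnona-2,4,6-trien-8-yn-1-ol | C#C/C(C)=C/C=C/C(C)=C/CO | intermediate
10 | tert-butyl{[(2E,4E,6E)-3,7-dimethylnona-2,4,6-trien-8-yn-1-yl]oxy}diphenylsilane | C#C/C(C)=C/C=C/C(C)=C/CO[Si](c1ccccc1)(c1ccccc1)C(C)(C)C | intermediate
11 | tert-butyl({(2E,4E,6E)-3,7-dimethyl-9-[(4S)-2,6,6-trimethyl-4-(triethylsilyloxy)cyclohex-1-en-1-yl]nona-2,4,6-trien-8-yn-1-yl}oxy)diphenylsilane | CC(C)(C)[Si](OC/C=C(C)/C=C/C=C(C)/C#CC1=C(C)C[C@H](O[Si](CC)(CC)CC)CC1(C)C)(c1ccccc1)c1ccccc1 | intermediate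
12 | (1S)-4-[(3E,5E,7E)-9-(tert-butyldiphenylsilyloxy)-3,7-dimethylnona-3,5,7-trien-1-yn-1-yl]-3,5,5-trimethylcyclohex-3-en-1-ol | CC(C)(C)[Si](OC/C=C(C)/C=C/C=C(C)/C#CC1=C(C)C[C@H](O)CC1(C)C)(c1ccccc1)c1ccccc1 | intermediate
13 | (1R,3R,6R)-6-[(3E,5E,7E)-9-(tert-butyldiphenylsilyloxy)-3,7-dimethylnona-3,5,7-trien-1-yn-1-yl]-1,5,5-trimethyl-7-oxabicyclo[4.1.0]heptan-3-ol (epoxide cis to the hydroxyl) | O[C@H]1C[C@@]2(C)O[C@@]2(C#C/C(C)=C/C=C/C(C)=C/CO[Si](c3ccccc3)(c3ccccc3)C(C)(C)C)C(C)(C)C1 | intermediate
14 | (1R,3R)-4-[(3E,5E,7E)-9-(tert-butyldiphenylsilyloxy)-3,7-dimethylnona-1,3,5,7-tetraen-1-ylidene]-3,5,5-trimethylcyclohexane-1,3-diol, (S)-allene axis (H-8 anti, C-9 syn to the tertiary OH) | CC1(C)C[C@@H](O)C[C@@](C)(O)C1=[C@@]=C([H])/C(C)=C/C=C/C(C)=C/CO[Si](c1ccccc1)(c1ccccc1)C(C)(C)C | intermediate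
15 | (2R,6R,7aR)-2-[(2E,4E,6E)-8-(tert-butyldiphenylsilyloxy)-6-methylocta-2,4,6-trien-2-yl]-4,4,7a-trimethyl-2,4,5,6,7,7a-hexahydro-1-benzofuran-6-ol | CC(C)(C)[Si](OC/C=C(C)/C=C/C=C(\C)[C@H]1C=C2C(C)(C)C[C@@H](O)C[C@@]2(C)O1)(c1ccccc1)c1ccccc1 | intermediate
16 | (2R,6R,7aR)-2-[(2E,4E,6E)-8-hydroxy-6-methylocta-2,4,6-trien-2-yl]-4,4,7a-trimethyl-2,4,5,6,7,7a-hexahydro-1-benzofuran-6-ol | OC/C=C(C)/C=C/C=C(\C)[C@H]1C=C2C(C)(C)C[C@@H](O)C[C@@]2(C)O1 | intermediate
17 | (2E,4E,6E)-7-[(2R,6R,7aR)-6-hydroxy-4,4,7a-trimethyl-2,4,5,6,7,7a-hexahydro-1-benzofuran-2-yl]-3-methylocta-2,4,6-trienal | O=C/C=C(C)/C=C/C=C(\C)[C@H]1C=C2C(C)(C)C[C@@H](O)C[C@@]2(C)O1 | intermediate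
18 | prop-2-yn-1-ol | C#CCO | starting material
19 | [(1E)-3-(dimethylalumanyloxy)-2-methylprop-1-en-1-yl]dimethylalumane | C[Al](C)/C=C(C)/CO[Al](C)C | intermediate
20 | (2E)-3-iodo-2-methylprop-2-en-1-ol | I/C=C(C)/CO | intermediate
21 | (2E)-3-iodo-2-methylprop-2-enal | I/C=C(C)/C=O | intermediate
22 | ethyl (2E,4E)-5-iodo-4-methylpenta-2,4-dienoate | I/C=C(C)/C=C/C(=O)OCC | intermediate
23 | (2E,4E)-5-iodo-4-methylpenta-2,4-dien-1-ol | I/C=C(C)/C=C/CO | intermediate
24 | (2E,4E)-5-iodo-4-methylpenta-2,4-dienal | I/C=C(C)/C=C/C=O | intermediate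
25 | (2E,4E,6E)-7-iodo-2,6-dimethylhepta-2,4,6-trienal | I/C=C(C)/C=C/C=C(\C)C=O | intermediate
26 | (2R,6R,7aR)-4,4,7a-trimethyl-2-[(2E,4E,6E,8E)-6-methyl-9-(4,4,5,5-tetramethyl-1,3,2-dioxaborolan-2-yl)nona-2,4,6,8-tetraen-2-yl]-2,4,5,6,7,7a-hexahydro-1-benzofuran-6-ol | CC1(C)OB(/C=C/C=C(C)/C=C/C=C(\C)[C@H]2C=C3C(C)(C)C[C@@H](O)C[C@@]3(C)O2)OC1(C)C | intermediate
27 | (2E,4E,6E,8E,10E,12E,14E)-15-[(2R,6R,7aR)-6-hydroxy-4,4,7a-trimethyl-2,4,5,6,7,7a-hexahydro-1-benzofuran-2-yl]-2,6,11-trimethylhexadeca-2,4,6,8,10,12,14-heptaenal | C\C(C=O)=C/C=C/C(C)=C/C=C/C=C(C)/C=C/C=C(\C)[C@H]1C=C2C(C)(C)C[C@@H](O)C[C@@]2(C)O1 | target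

**Step count and risks**

Total steps: 19. Longest linear sequence: 11 steps (steps 1, 2, 3, 7, 8, 9, 10, 11, 12, 13, 19).

Steps most likely to fail:

Step 10 (copper hydride SN2' reduction). The process at risk is chemoselectivity and stereochemical course: hydrocupration of the conjugated triene–yne or of the vinylallene product could compete with oxirane opening, and a copper-alkoxide-assisted syn elimination would erode the anti course and give the C6-epimeric axis, hence the 8-epimer after step 11. The fallback sets out from 13 and uses palladium(0)-catalysed hydrogenolysis with formate (Pd2(dba)3·CHCl3, n-Bu3P, HCO2H/Et3N, THF, rt). Oxidative addition opens the oxirane with inversion (anti-SN2') to a σ-allenylpalladium alkoxide, formate exchange and decarboxylation give the palladium hydride, and reductive elimination places H on C8 with retention at palladium. This is the same anti outcome without any metal hydride addition to the polyene; it returns to the route at 14 and no new compound arises (F0).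

Step 19 (key step). The processes at risk are γ-deprotonation of the polyenal by the lithiated bis(boronate) in place of 1,2-addition, incomplete B–O elimination or incomplete E-selectivity at C15=C15', and protodeboronation of the tetraenyl boronate before transmetallation. The stepwise fallback sets out from 17: Seyferth–Gilbert homologation with the Ohira–Bestmann reagent (K2CO3, MeOH, 0 °C → rt) should give the C21 terminal enyne F1. Zirconocene hydrochloride-catalysed syn-hydroboration with pinacolborane (Cp2Zr(H)Cl cat., Et3N cat., CH2Cl2, rt) then sets the E-C15=C15' geometry from the alkyne and returns to the route at boronate 26, now purified before use, which is coupled with 25 under the palladium conditions of step 19 to give 27.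

Step 11 (silver-catalysed ring closure). The processes at risk are silver-assisted ionisation of the bis-allylic C8–O bond of the product (the cation is stabilised by the donor-substituted triene), which would scramble C8, and slow closure at the hindered tertiary carbinol with competing isomerisation of the vinylallene. The fallback carries the chain as an electron-poor trienoate so that ionisation at C8 is disfavoured. It sets out from 5 and 8: Sonogashira coupling as in step 7 gives the silyl-protected enyne ester F2; PPTS/MeOH gives the hydroxy enyne ester F3; VO(acac)2/t-BuOOH gives the syn-epoxy ester F4. Because copper hydride would reduce the enoate, the anti-SN2' hydride is delivered here by the palladium/formate hydrogenolysis described above, giving the allenol ester F5. Ag(I) closure as in step 11 gives the furanoid ester F6, and DIBAL-H (CH2Cl2, −78 °C) reduces the ester and returns to the route at 16.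

Further compounds
F0 | step 10 | none | none
F1 | step 19 | (2R,6R,7aR)-4,4,7a-trimethyl-2-[(2E,4E,6E)-6-methylnona-2,4,6-trien-8-yn-2-yl]-2,4,5,6,7,7a-hexahydro-1-benzofuran-6-ol | C#C/C=C(C)/C=C/C=C(\C)[C@H]1C=C2C(C)(C)C[C@@H](O)C[C@@]2(C)O1
F2 | step 11 | ethyl (2E,4E,6E)-3,7-dimethyl-9-[(4S)-2,6,6-trimethyl-4-(triethylsilyloxy)cyclohex-1-en-1-yl]nona-2,4,6-trien-8-ynoate | CCOC(=O)/C=C(C)/C=C/C=C(C)/C#CC1=C(C)C[C@H](O[Si](CC)(CC)CC)CC1(C)C
F3 | step 11 | ethyl (2E,4E,6E)-9-[(4S)-4-hydroxy-2,6,6-trimethylcyclohex-1-en-1-yl]-3,7-dimethylnona-2,4,6-trien-8-ynoate | CCOC(=O)/C=C(C)/C=C/C=C(C)/C#CC1=C(C)C[C@H](O)CC1(C)C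
F4 | step 11 | ethyl (2E,4E,6E)-9-[(1R,4R,6R)-4-hydroxy-2,2,6-trimethyl-7-oxabicyclo[4.1.0]heptan-1-yl]-3,7-dimethylnona-2,4,6-trien-8-ynoate | O[C@H]1C[C@@]2(C)O[C@@]2(C#C/C(C)=C/C=C/C(C)=C/C(=O)OCC)C(C)(C)C1
F5 | step 11 | ethyl (2E,4E,6E)-9-[(2R,4R)-2,4-dihydroxy-2,6,6-trimethylcyclohexylidene]-3,7-dimethylnona-2,4,6,8-tetraenoate, (S)-allene axis | CC1(C)C[C@@H](O)C[C@@](C)(O)C1=[C@@]=C([H])/C(C)=C/C=C/C(C)=C/C(=O)OCC
F6 | step 11 | ethyl (2E,4E,6E)-7-[(2R,6R,7aR)-6-hydroxy-4,4,7a-trimethyl-2,4,5,6,7,7a-hexahydro-1-benzofuran-2-yl]-3-methylocta-2,4,6-trienoate | CCOC(=O)/C=C(C)/C=C/C=C(\C)[C@H]1C=C2C(C)(C)C[C@@H](O)C[C@@]2(C)O1
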